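**Retrosynthetic overview**
1. Acid ⇐ methyl ester; the (E)-C7=C8 trisubstituted olefin ⇐ two successive Negishi couplings (side-chain alkylzinc, then Me2Zn) on a 6-(2,2-dichlorovinyl)-1,2-dioxane.
2. C2–C3 bond and the C3 stereocenter ⇐ Mukaiyama-type addition of a ketene silyl acetal to a six-membered peroxycarbenium ion (key step; no oxa-Michael ring closure).
3. 1,2-Dioxane (the only ring, formed in step 5 from the transient oxirane of step 4) ⇐ 6-exo opening of a Sharpless epoxide by an ozonolysis-derived α-methoxy hydroperoxide; inversion sets C6, and both peroxide oxygens come from ozone.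
4. Epoxy alcohol ⇐ asymmetric epoxidation of a (Z)-dienol ⇐ Negishi coupling of (Z)-3-iodopent-2-en-1-ol with a homoallylic zinc reagent.
5. Both ethyl-bearing CH stereocenters (C4 and C10) ⇐ the same (S)-3-(bromomethyl)pent-1-ene, from one copper-catalysed asymmetric allylic ethylation of (E)-1,4-dibromobut-2-ene; the side chain by cross-metathesis with (E)-hex-3-ene.

Assumption: the ligand antipode named in step 2 is taken to be the one that gives the S bromide (checked once on the product; the mirror-image ligand is used otherwise); atom labels follow the target (C1 acid carbon, O1/O2 and C3–C6 ring, C7–C14 side chain).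

**Step 1**
Reactants: 1 pent-2-yn-1-ol
Product: 2 (Z)-3-iodopent-2-en-1-ol
Conditions: NaAlH2(OCH2CH2OMe)2 (1.5 equiv), THF, 0 to 20 °C; then I2, −78 to 0 °C; aqueous work-up
Reagents that add atoms: iodine, [I][I]
Why: Hydroxyl-directed trans-hydroalumination of the propargylic alcohol puts aluminium on C3 inside a five-membered alkoxyaluminate, and iodinolysis with retention gives only the Z vinyl iodide, which fixes the later olefin geometry.

**Step 2**
Reactants: 3 (E)-1,4-dibromobut-2-ene
Product: 4 (S)-3-(bromomethyl)pent-1-ene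
Conditions: EtMgBr (1.2 equiv), CuBr·SMe2 (3 mol%), (Rp)-1-[(R)-α-(dimethylamino)-2-(diphenylphosphino)benzyl]-2-(diphenylphosphino)ferrocene (Taniaphos, 3.6 mol%), CH2Cl2, −78 °C, slow addition of 3
Reagents that add atoms: ethylmagnesium bromide, CC[Mg]Br
Why: Copper-catalysed asymmetric allylic alkylation (SN2′) of an allylic bromide by a Grignard reagent, a known reaction type for 1,4-dihalobut-2-enes; the chiral diphosphine controls the face of the γ-attack and so sets the ethyl-bearing stereocenter, and the second bromide, now primary and homoallylic, is inert.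

**Step 3**
Reactants: 4 (S)-3-(bromomethyl)pent-1-ene; 2 (Z)-3-iodopent-2-en-1-ol
Product: 6 (2Z,5R)-3,5-diethylhepta-2,6-dien-1-ol, via alkylzinc bromide 5 (not isolated)
Conditions: 4, activated Zn dust, LiCl, THF, 50 °C; then 2, Pd(OAc)2 (2 mol%), SPhos (4 mol%), THF, 25 °C
Reagents that add atoms: none
Why: Zinc insertion followed by Negishi sp3–sp2 coupling, which retains the vinyl iodide geometry and outpaces protonolysis by the free hydroxyl; the stereocenter is β to zinc and untouched (the descriptor changes from S to R only through the priority change).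

**Step 4**
Reactants: 6 (2Z,5R)-3,5-diethylhepta-2,6-dien-1-ol
Product: 7 [(2R,3S)-3-ethyl-3-[(2R)-2-ethylbut-3-en-1-yl]oxiran-2-yl]methanol
Conditions: Ti(OiPr)4 (10 mol%), D-(−)-diethyl tartrate (12 mol%), t-BuOOH (2 equiv), 4 Å molecular sieves, CH2Cl2, −20 °C
Reagents that add atoms: tert-butyl hydroperoxide, CC(C)(C)OO
Why: Katsuki–Sharpless asymmetric epoxidation touches only the allylic-alcohol olefin, and the D-(−)-tartrate delivers oxygen to the face that gives the (2R,3S) epoxide of this nerol-type Z alcohol (reagent control; nerol gives the 2S,3R epoxide with the L-(+) ester).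

**Step 5**
Reactants: 7 [(2R,3S)-3-ethyl-3-[(2R)-2-ethylbut-3-en-1-yl]oxiran-2-yl]methanol
Product: 9 (1R)-1-[(3R,5R)-3,5-diethyl-6-methoxy-1,2-dioxan-3-yl]ethane-1,2-diol (both epimers at the acetal carbon), via methoxy hydroperoxide 8 (not isolated)
Conditions: O3, CH2Cl2/MeOH 4:1, −78 °C, N2 purge; solvent changed cold to CH2Cl2; camphorsulfonic acid (5 mol%), −20 to 0 °C; Et3N quench
Reagents that add atoms: ozone, [O-][O+]=O; methanol, CO
Why: Proposed new method: ozone cleaves the only remaining C=C (Criegee mechanism) mainly to the alkyl-substituted carbonyl oxide at C3 plus formaldehyde, methanol traps it as the α-methoxy hydroperoxide, and under mild acid this hydroperoxide opens the trisubstituted epoxide 6-exo at the tertiary carbon C6 by backside attack, which closes the 1,2-dioxane and converts the 3S epoxide carbon into the 6R tertiary peroxide with inversion; the closest known reaction types are the acid-catalysed intramolecular opening of epoxides by hydroperoxides to 1,2-dioxanes and the use of ozonolysis-derived hydroperoxy acetals as peroxide nucleophiles in cyclisations.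

**Step 6**
Reactants: 9 (1R)-1-[(3R,5R)-3,5-diethyl-6-methoxy-1,2-dioxan-3-yl]ethane-1,2-diol
Product: 10 (3R,5R)-3,5-diethyl-6-methoxy-1,2-dioxane-3-carbaldehyde
Conditions: NaIO4 (1.5 equiv), THF/aqueous NaH2PO4–Na2HPO4 buffer (pH 7), 0 °C
Reagents that add atoms: none
Why: Malaprade glycol cleavage is neutral and leaves the peroxide and the peroxyacetal alone, and the new aldehyde sits on a quaternary carbon, so C6 cannot epimerise.

**Step 7**
Reactants: 10 (3R,5R)-3,5-diethyl-6-methoxy-1,2-dioxane-3-carbaldehyde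
Product: 11 (3R,5R)-3-(2,2-dichloroethenyl)-3,5-diethyl-6-methoxy-1,2-dioxane
Conditions: (EtO)2P(O)CHCl2 (1.5 equiv), LiN(SiMe3)2 (1.4 equiv), THF, −78 °C; then 10, −78 to 20 °C
Reagents that add atoms: diethyl (dichloromethyl)phosphonate, CCOP(=O)(OCC)C(Cl)Cl
Why: Horner–Wadsworth–Emmons-type dichloromethylenation with a preformed, weakly basic phosphonate carbanion is phosphine-free (no peroxide reduction), reacts with hindered aldehydes, and creates no stereocenter.

**Step 8**
Reactants: 11 (3R,5R)-3-(2,2-dichloroethenyl)-3,5-diethyl-6-methoxy-1,2-dioxane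
Product: 12 methyl 2-[(3R,4R,6R)-6-(2,2-dichloroethenyl)-4,6-diethyl-1,2-dioxan-3-yl]acetate
Conditions: CH2=C(OMe)OSiMe2tBu (2 equiv), TMSOTf (0.3 equiv), CH2Cl2, −78 °C; Et3N, then aqueous NaHCO3
Reagents that add atoms: 1-(tert-butyldimethylsilyloxy)-1-methoxyethene, C=C(OC)O[Si](C)(C)C(C)(C)C
Why: Mukaiyama-type addition of a ketene silyl acetal to a cyclic peroxycarbenium ion: TMSOTf removes the methoxy group, the ion sits in the half-chair with the C4 ethyl and the C6 dichlorovinyl group pseudo-equatorial (the other half-chair would make them 1,3-diaxial), and attack along the axial, chair-forming trajectory places the acetate arm cis to the C4 ethyl group (3R), while the electron-poor dichlorovinyl group keeps the C6–O bond from ionising.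

**Step 9**
Reactants: 4 (S)-3-(bromomethyl)pent-1-ene; 13 (E)-hex-3-ene
Product: 14 (3E,5S)-5-(bromomethyl)hept-3-ene
Conditions: 13 (5 equiv), second-generation Hoveyda–Grubbs catalyst RuCl2(H2IMes)(=CH-C6H4-2-OiPr) (2 mol%), CH2Cl2, 40 °C; chromatography on AgNO3-impregnated silica gel
Reagents that add atoms: none
Why: Olefin cross-metathesis of the terminal vinyl group with excess internal olefin gives the thermodynamically favoured E-disubstituted alkene (the allylic branch raises E selectivity, and the minor Z isomer is removed on silver nitrate silica) without touching the stereocenter.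

**Step 10**
Reactants: 14 (3E,5S)-5-(bromomethyl)hept-3-ene; 12 methyl 2-[(3R,4R,6R)-6-(2,2-dichloroethenyl)-4,6-diethyl-1,2-dioxan-3-yl]acetate
Product: 16 methyl 2-[(3R,4R,6R)-6-[(1Z,4R,5E)-2-chloro-4-ethylocta-1,5-dien-1-yl]-4,6-diethyl-1,2-dioxan-3-yl]acetate, via alkylzinc bromide 15 (not isolated)
Conditions: 14, activated Zn dust, LiCl, THF, 50 °C; then 12, PdCl2(DPEphos) (5 mol%), THF/DMF, 25 to 40 °C
Reagents that add atoms: none
Why: Negishi trans-selective monoalkylation of a 1,1-dichloroalkene: zerovalent palladium inserts into the C–Cl bond trans to the bulky ring carbon, so the side chain enters trans to C6; alkylzinc halides tolerate the ester, and dialkyl peroxides are known to survive palladium cross-couplings.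

**Step 11**
Reactants: 16 methyl 2-[(3R,4R,6R)-6-[(1Z,4R,5E)-2-chloro-4-ethylocta-1,5-dien-1-yl]-4,6-diethyl-1,2-dioxan-3-yl]acetate
Product: 17 methyl 2-[(3R,4R,6R)-4,6-diethyl-6-[(1E,4R,5E)-4-ethyl-2-methylocta-1,5-dien-1-yl]-1,2-dioxan-3-yl]acetate
Conditions: Me2Zn (1.5 equiv), Pd(PtBu3)2 (5 mol%), THF, 40 °C
Reagents that add atoms: dimethylzinc, C[Zn]C
Why: Negishi methylation of the remaining alkenyl chloride proceeds with retention, so methyl ends up cis to C6 and the C7=C8 olefin is E.

**Step 12**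
Reactants: 17 methyl 2-[(3R,4R,6R)-4,6-diethyl-6-[(1E,4R,5E)-4-ethyl-2-methylocta-1,5-dien-1-yl]-1,2-dioxan-3-yl]acetate
Product: 18 2-[(3R,4R,6R)-4,6-diethyl-6-[(1E,4R,5E)-4-ethyl-2-methylocta-1,5-dien-1-yl]-1,2-dioxan-3-yl]acetic acid (CNP0136940.4)
Conditions: LiOH·H2O (3 equiv), THF/H2O 3:1, 0 to 20 °C; then 1 M HCl to pH 3
Reagents that add atoms: lithium hydroxide, [Li+].[OH-]
Why: Saponification: hydroxide adds to the ester carbonyl much faster than it deprotonates C2, so the β-peroxy ester is cleaved without E1cB ring opening and no stereocenter is touched.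

**Compound list**
1 | pent-2-yn-1-ol | CCC#CCO | starting material
2 | (Z)-3-iodopent-2-en-1-ol | CC/C(I)=C/CO | intermediate
3 | (E)-1,4-dibromobut-2-ene | BrC/C=C/CBr | starting material
4 | (S)-3-(bromomethyl)pent-1-ene | C=C[C@H](CC)CBr | intermediate
5 | [(2S)-2-ethylbut-3-en-1-yl]zinc bromide | C=C[C@H](CC)C[Zn]Br | intermediate
6 | (2Z,5R)-3,5-diethylhepta-2,6-dien-1-ol | OC/C=C(/CC)C[C@@H](CC)C=C | intermediate
7 | [(2R,3S)-3-ethyl-3-[(2R)-2-ethylbut-3-en-1-yl]oxiran-2-yl]methanol | OC[C@H]1O[C@@]1(CC)C[C@@H](CC)C=C | intermediate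
8 | [(2R,3S)-3-ethyl-3-[(2R)-2-ethyl-3-hydroperoxy-3-methoxypropyl]oxiran-2-yl]methanol (both epimers at the acetal carbon) | OC[C@H]1O[C@@]1(CC)C[C@@H](CC)C(OC)OO | intermediate
9 | (1R)-1-[(3R,5R)-3,5-diethyl-6-methoxy-1,2-dioxan-3-yl]ethane-1,2-diol (both epimers at the acetal carbon) | OC[C@@H](O)[C@@]1(CC)C[C@@H](CC)C(OC)OO1 | intermediate
10 | (3R,5R)-3,5-diethyl-6-methoxy-1,2-dioxane-3-carbaldehyde | O=C[C@@]1(CC)C[C@@H](CC)C(OC)OO1 | intermediate
11 | (3R,5R)-3-(2,2-dichloroethenyl)-3,5-diethyl-6-methoxy-1,2-dioxane | ClC(Cl)=C[C@@]1(CC)C[C@@H](CC)C(OC)OO1 | intermediate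
12 | methyl 2-[(3R,4R,6R)-6-(2,2-dichloroethenyl)-4,6-diethyl-1,2-dioxan-3-yl]acetate | ClC(Cl)=C[C@@]1(CC)C[C@@H](CC)[C@@H](CC(=O)OC)OO1 | intermediate
13 | (E)-hex-3-ene | CC/C=C/CC | starting material
14 | (3E,5S)-5-(bromomethyl)hept-3-ene | CC/C=C/[C@H](CC)CBr | intermediate
15 | [(2S,3E)-2-ethylhex-3-en-1-yl]zinc bromide | CC/C=C/[C@H](CC)C[Zn]Br | intermediate
16 | methyl 2-[(3R,4R,6R)-6-[(1Z,4R,5E)-2-chloro-4-ethylocta-1,5-dien-1-yl]-4,6-diethyl-1,2-dioxan-3-yl]acetate | CC/C=C/[C@H](CC)C/C(Cl)=C/[C@@]1(CC)C[C@@H](CC)[C@@H](CC(=O)OC)OO1 | intermediate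
17 | methyl 2-[(3R,4R,6R)-4,6-diethyl-6-[(1E,4R,5E)-4-ethyl-2-methylocta-1,5-dien-1-yl]-1,2-dioxan-3-yl]acetate | CC/C=C/[C@H](CC)C/C(C)=C/[C@@]1(CC)C[C@@H](CC)[C@@H](CC(=O)OC)OO1 | intermediate
18 | 2-[(3R,4R,6R)-4,6-diethyl-6-[(1E,4R,5E)-4-ethyl-2-methylocta-1,5-dien-1-yl]-1,2-dioxan-3-yl]acetic acid | CC/C=C/[C@H](CC)C/C(C)=C/[C@@]1(CC)C[C@@H](CC)[C@@H](CC(=O)O)OO1 | target

**Step count and risk**
Total: 12 steps. Longest linear sequence: 10 steps (steps 2, 3, 4, 5, 6, 7, 8, 10, 11, 12 from 3; equally steps 1, 3 to 8, 10 to 12 from 1).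

Most likely to fail, first: step 5. The primary ozonide can also cleave the other way, the methoxy hydroperoxide may be too weak a nucleophile for the epoxide, and the free C7 hydroxyl of 9 can exchange into the peroxyacetal under acid. The fallback sets out from 7 and comes back at 12, closing the ring by the conventional oxa-Michael route. Cross-metathesis of 7 with methyl acrylate (second-generation Hoveyda–Grubbs catalyst) gives methyl (2E,4R)-4-ethyl-5-[(2S,3R)-2-ethyl-3-(hydroxymethyl)oxiran-2-yl]pent-2-enoate F1. Ethereal H2O2 with catalytic H3PMo12O40 opens the epoxide at the tertiary carbon with inversion to methyl (2E,4R,6R,7R)-4,6-diethyl-6-hydroperoxy-7,8-dihydroxyoct-2-enoate F2. Et2NH in CF3CH2OH then closes the dioxane by intramolecular oxa-Michael addition to methyl 2-[(3R,4R,6R)-6-[(1R)-1,2-dihydroxyethyl]-4,6-diethyl-1,2-dioxan-3-yl]acetate F3, which is separated from its 3-epimer. NaIO4 cleaves F3 to methyl 2-[(3R,4R,6R)-4,6-diethyl-6-formyl-1,2-dioxan-3-yl]acetate F4, and the dichloromethylenation of step 7 applied to F4 gives 12.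

Second: step 8. The 3,4-cis outcome rests on the axial-attack model, and the Lewis acid could instead fragment the aldehyde-derived peroxyacetal. The fallback sets out from 11 and comes back at 12. Mild hydrolysis of the methyl peroxyacetal (p-TsOH·H2O, THF/H2O) gives the lactol (4R,6R)-6-(2,2-dichloroethenyl)-4,6-diethyl-1,2-dioxan-3-ol F5. Wittig reaction of its open hydroperoxy-aldehyde form with Ph3P=CHCO2Me gives methyl (2E,4R,6R)-8,8-dichloro-4,6-diethyl-6-hydroperoxyocta-2,7-dienoate F6. Et2NH in CF3CH2OH recloses the ring by oxa-Michael addition to 12, which is separated from the 3-epimer.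

Third: step 10. The risks are peroxide tolerance of the palladium catalyst, mono-selectivity and β-hydride loss at a hindered dichloroalkene. The fallback sets out from 10 and comes back at 17, building the C7=C8 bond by olefination without palladium. The ketene silyl acetal addition of step 8 is run on 10 itself (TMSOTf activates the acetal, not the hindered aldehyde) to give methyl 2-[(3R,4R,6R)-4,6-diethyl-6-formyl-1,2-dioxan-3-yl]acetate F7. Separately, 14 alkylates the lithium anion of 5-(ethylsulfonyl)-1-phenyl-1H-tetrazole (LiN(SiMe3)2, THF/DMPU) to give 5-{[(4R,5E)-4-ethyloct-5-en-2-yl]sulfonyl}-1-phenyl-1H-tetrazole F8. Julia–Kocienski olefination of F7 with F8 (KN(SiMe3)2, DME, −60 °C) gives 17 after separation of the C7=C8 isomers.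

**Further compounds**
F1 | step 5 | methyl (2E,4R)-4-ethyl-5-[(2S,3R)-2-ethyl-3-(hydroxymethyl)oxiran-2-yl]pent-2-enoate | OC[C@H]1O[C@@]1(CC)C[C@@H](CC)/C=C/C(=O)OC
F2 | step 5 | methyl (2E,4R,6R,7R)-4,6-diethyl-6-hydroperoxy-7,8-dihydroxyoct-2-enoate | OC[C@@H](O)[C@](CC)(OO)C[C@@H](CC)/C=C/C(=O)OC
F3 | step 5 | methyl 2-[(3R,4R,6R)-6-[(1R)-1,2-dihydroxyethyl]-4,6-diethyl-1,2-dioxan-3-yl]acetate | OC[C@@H](O)[C@@]1(CC)C[C@@H](CC)[C@@H](CC(=O)OC)OO1
F4 | step 5 | methyl 2-[(3R,4R,6R)-4,6-diethyl-6-formyl-1,2-dioxan-3-yl]acetate | O=C[C@@]1(CC)C[C@@H](CC)[C@@H](CC(=O)OC)OO1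
F5 | step 8 | (4R,6R)-6-(2,2-dichloroethenyl)-4,6-diethyl-1,2-dioxan-3-ol | ClC(Cl)=C[C@@]1(CC)C[C@@H](CC)C(O)OO1
F6 | step 8 | methyl (2E,4R,6R)-8,8-dichloro-4,6-diethyl-6-hydroperoxyocta-2,7-dienoate | ClC(Cl)=C[C@](CC)(OO)C[C@@H](CC)/C=C/C(=O)OC
F7 | step 10 | methyl 2-[(3R,4R,6R)-4,6-diethyl-6-formyl-1,2-dioxan-3-yl]acetate | O=C[C@@]1(CC)C[C@@H](CC)[C@@H](CC(=O)OC)OO1
F8 | step 10 | 5-{[(4R,5E)-4-ethyloct-5-en-2-yl]sulfonyl}-1-phenyl-1H-tetrazole | CC/C=C/[C@H](CC)CC(C)S(=O)(=O)c1nnnn1-c1ccccc1
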